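**Retrosynthetic overview**

Numbering (daucane): C1 quaternary angular-methyl carbon, C2=C3, C4 isopropyl carbinol, C5 ring-fusion CH, C6 acyloxy CH, C7, C8 methyl carbinol, C9, C10. Feature: in the five-membered ring (C1–C5) the quaternary C1 lies beside the C2=C3 bond and the oxygenated C4. This is the pattern of a 4,4-disubstituted cyclopent-2-enone, which a 3-pivaloyloxy-1,4-enyne (alkene C1=C2, ester carbon C3, alkyne C4≡C5) gives by gold-catalysed acyloxy shift and C5–C1 closure.
Disconnections: C6–O ester; C6 configuration by oxidation and hydroxyl-directed reduction; C4–isopropyl by organocerium addition; C5–H and C4=O from a 5,6-epoxy C4-carbinol by 1,2-hydride shift; C5–C6 by intramolecular Mukaiyama aldol on the C6 acetal, then elimination; C1–C5 by the gold step; C3–C4 by asymmetric alkynylation of the E-enal; chain C6–C10 with C8 from (R)-linalool.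
Ring order: five-membered ring first (step 14), seven-membered ring second (step 15).
Stereochemical relay: C8 from linalool; C3 (step 11) → C1 (step 14); temporary C4 carbinol (step 17) → C5 (steps 18 and 19) → C4 (step 20) → C6 (step 22).

Key step: step 14

Assumption: commercial (R)-(−)-linalool is used as supplied; α and β refer to the drawing of the target in which the C1 methyl group is β; "daucane" means the 4-isopropyl-1,8-dimethylbicyclo[5.3.0]decane skeleton numbered as above.

**Route**

Step 1
Reactants: 1 (R)-linalool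
Product: 2 (R)-3,7-dimethyl-3-(triethylsilyloxy)octa-1,6-diene
Conditions: Et3SiOTf, 2,6-lutidine, CH2Cl2, 0 °C
Reagents that add atoms: triethylsilyl trifluoromethanesulfonate, CC[Si](CC)(CC)OS(=O)(=O)C(F)(F)F
Why: O-Silylation of the hindered tertiary allylic alcohol needs the silyl triflate with a non-nucleophilic base and leaves the chiral-pool C8 stereocentre untouched.

Step 2
Reactants: 2 (R)-3,7-dimethyl-3-(triethylsilyloxy)octa-1,6-diene
Product: 3 (R)-3,7-dimethyl-3-(triethylsilyloxy)oct-6-en-1-ol
Conditions: 9-BBN, THF, 0 °C → rt; then NaOH, H2O2, 0 °C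
Reagents that add atoms: hydrogen peroxide, OO
Why: Hydroboration–oxidation with the bulky dialkylborane 9-BBN should take the monosubstituted vinyl group in preference to the trisubstituted alkene and place oxygen on the terminal carbon (anti-Markovnikov), which becomes C6.

Step 3
Reactants: 3 (R)-3,7-dimethyl-3-(triethylsilyloxy)oct-6-en-1-ol
Product: 4 (R)-3,7-dimethyl-3-(triethylsilyloxy)oct-6-enal
Conditions: Dess–Martin periodinane, pyridine, CH2Cl2, 0 °C → rt
Reagents that add atoms: none
Why: Dess–Martin oxidation converts the primary alcohol into the aldehyde under non-aqueous buffered conditions that should not provoke β-elimination of the silyloxy group.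

Step 4
Reactants: 4 (R)-3,7-dimethyl-3-(triethylsilyloxy)oct-6-enal
Product: 5 (R)-8,8-dimethoxy-2,6-dimethyl-6-(triethylsilyloxy)oct-2-ene
Conditions: HC(OMe)3, CeCl3·7H2O (cat.), MeOH, rt
Reagents that add atoms: trimethyl orthoformate, COC(OC)OC
Why: Acetalisation with the orthoester under mild CeCl3 catalysis masks the C6 aldehyde as the dimethyl acetal without cleaving the tertiary silyl ether.

Step 5
Reactants: 5 (R)-8,8-dimethoxy-2,6-dimethyl-6-(triethylsilyloxy)oct-2-ene
Product: 6 (R)-6,6-dimethoxy-4-methyl-4-(triethylsilyloxy)hexanal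
Conditions: O3, CH2Cl2, −78 °C (indicator end point); then PPh3, −78 °C → rt
Reagents that add atoms: ozone, [O-][O+]=O
Why: Ozonolysis with reductive work-up cleaves the one remaining electron-rich alkene to the aldehyde whose carbonyl carbon becomes C1, the acetal being far less reactive towards ozone.

Step 6
Reactants: 6 (R)-6,6-dimethoxy-4-methyl-4-(triethylsilyloxy)hexanal
Product: 7 (5R)-7,7-dimethoxy-5-methyl-5-(triethylsilyloxy)heptan-2-ol as a C2 epimer mixture
Conditions: MeMgBr, THF, −78 → 0 °C
Reagents that add atoms: methylmagnesium bromide, C[Mg]Br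
Why: Grignard addition to the aldehyde brings in the carbon of the future angular methyl group, and the new carbinol centre is of no consequence because it is oxidised next.

Step 7
Reactants: 7 (5R)-7,7-dimethoxy-5-methyl-5-(triethylsilyloxy)heptan-2-ol
Product: 8 (R)-7,7-dimethoxy-5-methyl-5-(triethylsilyloxy)heptan-2-one
Conditions: Dess–Martin periodinane, pyridine, CH2Cl2, rt
Reagents that add atoms: none
Why: Dess–Martin oxidation of the secondary alcohol gives the methyl ketone.

Step 8
Reactants: 8 (R)-7,7-dimethoxy-5-methyl-5-(triethylsilyloxy)heptan-2-one; 9 triethyl phosphonoacetate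
Product: 10 ethyl (R,E)-8,8-dimethoxy-3,6-dimethyl-6-(triethylsilyloxy)oct-2-enoate
Conditions: NaH, THF, 0 °C → reflux
Reagents that add atoms: none
Why: Horner–Wadsworth–Emmons olefination of the methyl ketone should give mainly the E enoate (ester trans to the longer chain), the minor Z isomer being removed by chromatography.

Step 9
Reactants: 10 ethyl (R,E)-8,8-dimethoxy-3,6-dimethyl-6-(triethylsilyloxy)oct-2-enoate
Product: 11 (R,E)-8,8-dimethoxy-3,6-dimethyl-6-(triethylsilyloxy)oct-2-en-1-ol
Conditions: i-Bu2AlH, CH2Cl2, −78 °C; aqueous potassium sodium tartrate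
Reagents that add atoms: none
Why: Hydride reduction of the enoate with i-Bu2AlH at low temperature gives the allylic alcohol by 1,2-reduction without touching the acetal or the silyl ether.

Step 10
Reactants: 11 (R,E)-8,8-dimethoxy-3,6-dimethyl-6-(triethylsilyloxy)oct-2-en-1-ol
Product: 12 (R,E)-8,8-dimethoxy-3,6-dimethyl-6-(triethylsilyloxy)oct-2-enal
Conditions: MnO2, CH2Cl2, rt
Reagents that add atoms: none
Why: MnO2 oxidises the allylic alcohol selectively to the enal (allylic oxidation) with retention of the E geometry.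

Step 11
Reactants: 12 (R,E)-8,8-dimethoxy-3,6-dimethyl-6-(triethylsilyloxy)oct-2-enal; 13 trimethylsilylacetylene
Product: 14 (3S,4E,8R)-10,10-dimethoxy-5,8-dimethyl-8-(triethylsilyloxy)-1-(trimethylsilyl)dec-4-en-1-yn-3-ol
Conditions: Me2Zn, (R,R)-ProPhenol [2,6-bis{[(R)-2-(hydroxydiphenylmethyl)pyrrolidin-1-yl]methyl}-4-methylphenol] (10 mol %), Ph3P=O (20 mol %), toluene, 0 °C
Reagents that add atoms: none
Why: Catalytic asymmetric alkynylation, in which the dinuclear zinc–ProPhenol complex delivers the zinc acetylide to one face of the enal and sets C3 as S by reagent control, the ligand antipode being the one that gives this configuration (the other antipode is equally available).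

Step 12
Reactants: 14 (3S,4E,8R)-10,10-dimethoxy-5,8-dimethyl-8-(triethylsilyloxy)-1-(trimethylsilyl)dec-4-en-1-yn-3-ol
Product: 15 (3S,4E,8R)-10,10-dimethoxy-5,8-dimethyl-8-(triethylsilyloxy)dec-4-en-1-yn-3-ol
Conditions: K2CO3 (cat.), MeOH, 0 °C
Reagents that add atoms: none
Why: Base-catalysed methanolysis cleaves only the C(sp)–Si bond (protodesilylation), the tertiary silyl ether being inert to K2CO3 in methanol.

Step 13
Reactants: 15 (3S,4E,8R)-10,10-dimethoxy-5,8-dimethyl-8-(triethylsilyloxy)dec-4-en-1-yn-3-ol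
Product: 16 (3S,4E,8R)-10,10-dimethoxy-5,8-dimethyl-8-(triethylsilyloxy)dec-4-en-1-yn-3-yl pivalate
Conditions: pivaloyl chloride, pyridine, DMAP (cat.), CH2Cl2, 0 °C → rt
Reagents that add atoms: pivaloyl chloride, CC(C)(C)C(=O)Cl
Why: DMAP-catalysed acylation of the secondary alcohol (esterification with retention at C3) installs the migrating group for the gold step.

Step 14
Reactants: 16 (3S,4E,8R)-10,10-dimethoxy-5,8-dimethyl-8-(triethylsilyloxy)dec-4-en-1-yn-3-yl pivalate
Product: 18 (R)-4-[(R)-5,5-dimethoxy-3-methyl-3-(triethylsilyloxy)pentyl]-4-methylcyclopent-2-en-1-one, via cyclopentadienyl pivalate 17 (not isolated)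
Conditions: Ph3PAuCl (5 mol %), AgSbF6 (5 mol %), wet CH3CN, −20 °C
Reagents that add atoms: none
Why: Cationic monovalent gold activates the terminal alkyne, the pivalate carbonyl oxygen adds to C4 and the C3–O bond ionises, so that the ester shifts 1,2 and a gold-bound pentadienyl cation results whose C5 terminus bonds to C1; loss of gold gives dienyl pivalate 17, which the wet solvent hydrolyses to the C4 ketone. The closest known reaction type is the gold-catalysed Rautenstrauch rearrangement of 1-ethynyl-2-propenyl pivalates to cyclopentenones, quaternary centres included. The five-membered ring closes by a Nazarov-like conrotatory 4π closure of the helical cation (C5–C1 bond). The new quaternary centre C1 is controlled by the C3 configuration and the E alkene geometry: C5 bonds to the alkene face opposite the departing C3–O bond before the helix can invert (centre-to-helix-to-centre transfer), so the 3S,E substrate should place the methyl group on the β face. The step needs 1,2- rather than 1,3-acyloxy migration, which the terminal alkyne secures, and ring closure faster than racemisation of the cation, which the low temperature and the pivalate favour.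

Step 15
Reactants: 18 (R)-4-[(R)-5,5-dimethoxy-3-methyl-3-(triethylsilyloxy)pentyl]-4-methylcyclopent-2-en-1-one
Product: 20 (3aS,6R)-8-methoxy-3a,6-dimethyl-6-(triethylsilyloxy)-4,5,6,7,8,8a-hexahydroazulen-1(3aH)-one as a C8/C8a epimer mixture, via trimethylsilyl dienol ether 19 (not isolated)
Conditions: LiN(i-Pr)2, THF, −78 °C, then Me3SiCl; pentane filtration; Me3SiOTf (10 mol %), CH2Cl2 (5 mM), −78 °C
Reagents that add atoms: chlorotrimethylsilane, C[Si](C)(C)Cl (its atoms stay only in intermediate 19)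
Why: Kinetic deprotonation at C5, the only enolisable position of 18, and O-silylation give 2-silyloxydiene 19, whose C5 adds to the oxocarbenium ion generated from the acetal by catalytic Me3SiOTf (intramolecular Mukaiyama aldol reaction with an acetal, seven-membered ring closure at high dilution), the C5 and C6 configurations being erased in the next step.

Step 16
Reactants: 20 (3aS,6R)-8-methoxy-3a,6-dimethyl-6-(triethylsilyloxy)-4,5,6,7,8,8a-hexahydroazulen-1(3aH)-one
Product: 21 (3aS,6R)-3a,6-dimethyl-6-(triethylsilyloxy)-4,5,6,7-tetrahydroazulen-1(3aH)-one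
Conditions: DBU, CH2Cl2, rt
Reagents that add atoms: none
Why: E1cB elimination of methanol by the amidine base gives the cross-conjugated dienone with the C5=C6 bond inside the seven-membered ring.

Step 17
Reactants: 21 (3aS,6R)-3a,6-dimethyl-6-(triethylsilyloxy)-4,5,6,7-tetrahydroazulen-1(3aH)-one
Product: 22 (1S,3aS,6R)-3a,6-dimethyl-6-(triethylsilyloxy)-1,3a,4,5,6,7-hexahydroazulen-1-ol
Conditions: (R)-2-methyl-CBS-oxazaborolidine [(R)-1-methyl-3,3-diphenyltetrahydro-1H,3H-pyrrolo[1,2-c][1,3,2]oxazaborole] (20 mol %), catecholborane, toluene, −78 °C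
Reagents that add atoms: none
Why: Corey–Bakshi–Shibata reduction, in which the oxazaborolidine–borane complex binds the carbonyl oxygen anti to the bulkier fully substituted C5 flank and delivers hydride 1,2 to the α face, so that the temporary C4 carbinol is set as β-OH by reagent control.

Step 18
Reactants: 22 (1S,3aS,6R)-3a,6-dimethyl-6-(triethylsilyloxy)-1,3a,4,5,6,7-hexahydroazulen-1-ol
Product: 23 8,8a-β-epoxide of 22 (oxirane oxygen on the face of the C1 hydroxyl)
Conditions: VO(acac)2 (5 mol %), t-BuOOH, 2,6-lutidine, CH2Cl2, 0 °C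
Reagents that add atoms: tert-butyl hydroperoxide, CC(C)(C)OO
Why: Vanadium-catalysed hydroxyl-directed epoxidation transfers oxygen syn to the C4 hydroxyl, to the β face of the more electron-rich trisubstituted C5=C6 alkene, whose O–C4–C5=C6 dihedral angle fits the vanadate ester better than that of the hindered C2=C3 alkene.

Step 19
Reactants: 23 8,8a-β-epoxide of 22
Product: 25 (3aS,6R,8R,8aS)-3a,6-dimethyl-6-(triethylsilyloxy)-8-(trimethylsilyloxy)-4,5,6,7,8,8a-hexahydroazulen-1(3aH)-one, via epoxy silyl ether 24 (not isolated)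
Conditions: Me3SiOTf (1.5 equiv), i-Pr2NEt, 4 Å molecular sieves, CH2Cl2, −78 → −40 °C
Reagents that add atoms: trimethylsilyl trifluoromethanesulfonate, C[Si](C)(C)OS(=O)(=O)C(F)(F)F
Why: After O-silylation the silyl triflate opens the oxirane at the tertiary C5 and the α-oriented C4 hydrogen, anti to the breaking C5–O bond, shifts suprafacially to C5 (semipinacol 1,2-hydride shift of a 2,3-epoxy silyl ether, the non-aldol aldol process), which sets H5 α and thereby the trans ring fusion stereospecifically, regenerates the C4 enone and leaves C6 with a β silyloxy group.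

Step 20
Reactants: 25 (3aS,6R,8R,8aS)-3a,6-dimethyl-6-(triethylsilyloxy)-8-(trimethylsilyloxy)-4,5,6,7,8,8a-hexahydroazulen-1(3aH)-one
Product: 27 (1S,4S,5S,6R,8R)-8-(triethylsilyloxy)dauc-2-ene-4,6-diol (6β-OH), via silyl ether 26 (not isolated)
Conditions: i-PrMgCl, CeCl3 (anhydrous), THF, −78 °C; then aqueous citric acid, 0 °C
Reagents that add atoms: isopropylmagnesium chloride, CC(C)[Mg]Cl
Why: The organocerium reagent adds 1,2 to the enone without enolising C5 (organocerium carbonyl addition) and approaches C4 from the α face, past H5 and away from the β-oriented C5–C6 bond and angular methyl group, which gives the 4β-hydroxy-4α-isopropyl centre, and the dilute acid of the work-up removes the labile trimethylsilyl ether.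

Step 21
Reactants: 27 (1S,4S,5S,6R,8R)-8-(triethylsilyloxy)dauc-2-ene-4,6-diol
Product: 28 (1S,4S,5R,8R)-4-hydroxy-8-(triethylsilyloxy)dauc-2-en-6-one
Conditions: Dess–Martin periodinane, pyridine, CH2Cl2, 0 °C
Reagents that add atoms: none
Why: Dess–Martin oxidation can affect only the secondary C6 hydroxyl, and its neutral conditions should avoid retro-aldol cleavage and C5 epimerisation of the β-hydroxy ketone, in which the C6 carbon already lies trans to the isopropyl group.

Step 22
Reactants: 28 (1S,4S,5R,8R)-4-hydroxy-8-(triethylsilyloxy)dauc-2-en-6-one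
Product: 29 (1S,4S,5S,6S,8R)-8-(triethylsilyloxy)dauc-2-ene-4,6-diol (6α-OH)
Conditions: Me4NBH(OAc)3, AcOH/CH3CN (1:1), −30 °C
Reagents that add atoms: none
Why: Hydroxyl-directed reduction of Evans–Saksena type, in which the C4 hydroxyl exchanges onto boron and delivers hydride intramolecularly to the β face of the C6 carbonyl, which should give the 4,6-anti diol with the 6α-hydroxyl and axial H6 of the target.

Step 23
Reactants: 30 vanillic acid
Product: 32 4-(tert-butyldimethylsilyloxy)-3-methoxybenzoic acid, via bis-silyl compound 31 (not isolated)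
Conditions: t-BuMe2SiCl (2.2 equiv), imidazole, DMF, rt; then AcOH/THF/H2O, rt
Reagents that add atoms: tert-butyldimethylsilyl chloride, CC(C)(C)[Si](C)(C)Cl
Why: Silylation of both acidic OH groups followed by selective hydrolysis of the much more labile silyl ester leaves the phenol protected as its silyl ether.

Step 24
Reactants: 29 (1S,4S,5S,6S,8R)-8-(triethylsilyloxy)dauc-2-ene-4,6-diol; 32 4-(tert-butyldimethylsilyloxy)-3-methoxybenzoic acid
Product: 33 (1S,4S,5S,6S,8R)-4-hydroxy-8-(triethylsilyloxy)dauc-2-en-6-yl 4-(tert-butyldimethylsilyloxy)-3-methoxybenzoate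
Conditions: DCC, DMAP, CH2Cl2, rt
Reagents that add atoms: none
Why: Carbodiimide/DMAP (Steglich) esterification acylates the only secondary hydroxyl, C6–OH, with retention, the tertiary C4 hydroxyl being too hindered to react.

Step 25
Reactants: 33 (1S,4S,5S,6S,8R)-4-hydroxy-8-(triethylsilyloxy)dauc-2-en-6-yl 4-(tert-butyldimethylsilyloxy)-3-methoxybenzoate
Product: 34 (1S,4S,5S,6S,8R)-4,8-dihydroxydauc-2-en-6-yl 4-hydroxy-3-methoxybenzoate (CNP0113302.1)
Conditions: Bu4NF, AcOH (1:1), THF, 0 °C → rt
Reagents that add atoms: none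
Why: Acetic acid-buffered fluoride cleaves the aryl and the tertiary alkyl silyl ethers (fluoride desilylation) without ionising the tertiary allylic alcohol or moving the ester, and releases the target.

**Compound list**

1 | (R)-linalool, (R)-3,7-dimethylocta-1,6-dien-3-ol | CC(C)=CCC[C@@](C)(O)C=C | starting material
2 | (R)-3,7-dimethyl-3-(triethylsilyloxy)octa-1,6-diene | CC(C)=CCC[C@@](C)(O[Si](CC)(CC)CC)C=C | intermediate
3 | (R)-3,7-dimethyl-3-(triethylsilyloxy)oct-6-en-1-ol | CC(C)=CCC[C@@](C)(O[Si](CC)(CC)CC)CCO | intermediate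
4 | (R)-3,7-dimethyl-3-(triethylsilyloxy)oct-6-enal | CC(C)=CCC[C@@](C)(O[Si](CC)(CC)CC)CC=O | intermediate
5 | (R)-8,8-dimethoxy-2,6-dimethyl-6-(triethylsilyloxy)oct-2-ene | CC(C)=CCC[C@@](C)(O[Si](CC)(CC)CC)CC(OC)OC | intermediate
6 | (R)-6,6-dimethoxy-4-methyl-4-(triethylsilyloxy)hexanal | O=CCC[C@@](C)(O[Si](CC)(CC)CC)CC(OC)OC | intermediate
7 | (5R)-7,7-dimethoxy-5-methyl-5-(triethylsilyloxy)heptan-2-ol, both C2 epimers | CC(O)CC[C@@](C)(O[Si](CC)(CC)CC)CC(OC)OC | intermediate
8 | (R)-7,7-dimethoxy-5-methyl-5-(triethylsilyloxy)heptan-2-one | CC(=O)CC[C@@](C)(O[Si](CC)(CC)CC)CC(OC)OC | intermediate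
9 | triethyl phosphonoacetate | CCOC(=O)CP(=O)(OCC)OCC | starting material
10 | ethyl (R,E)-8,8-dimethoxy-3,6-dimethyl-6-(triethylsilyloxy)oct-2-enoate | CCOC(=O)/C=C(C)/CC[C@@](C)(O[Si](CC)(CC)CC)CC(OC)OC | intermediate
11 | (R,E)-8,8-dimethoxy-3,6-dimethyl-6-(triethylsilyloxy)oct-2-en-1-ol | OC/C=C(C)/CC[C@@](C)(O[Si](CC)(CC)CC)CC(OC)OC | intermediate
12 | (R,E)-8,8-dimethoxy-3,6-dimethyl-6-(triethylsilyloxy)oct-2-enal | O=C/C=C(C)/CC[C@@](C)(O[Si](CC)(CC)CC)CC(OC)OC | intermediate
13 | trimethylsilylacetylene | C#C[Si](C)(C)C | starting material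
14 | (3S,4E,8R)-10,10-dimethoxy-5,8-dimethyl-8-(triethylsilyloxy)-1-(trimethylsilyl)dec-4-en-1-yn-3-ol | C[Si](C)(C)C#C[C@@H](O)/C=C(C)/CC[C@@](C)(O[Si](CC)(CC)CC)CC(OC)OC | intermediate
15 | (3S,4E,8R)-10,10-dimethoxy-5,8-dimethyl-8-(triethylsilyloxy)dec-4-en-1-yn-3-ol | C#C[C@@H](O)/C=C(C)/CC[C@@](C)(O[Si](CC)(CC)CC)CC(OC)OC | intermediate
16 | (3S,4E,8R)-10,10-dimethoxy-5,8-dimethyl-8-(triethylsilyloxy)dec-4-en-1-yn-3-yl pivalate | C#C[C@@H](OC(=O)C(C)(C)C)/C=C(C)/CC[C@@](C)(O[Si](CC)(CC)CC)CC(OC)OC | intermediate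
17 | (S)-3-[(R)-5,5-dimethoxy-3-methyl-3-(triethylsilyloxy)pentyl]-3-methylcyclopenta-1,4-dien-1-yl pivalate | CC(C)(C)C(=O)OC1=C[C@@](C)(CC[C@@](C)(O[Si](CC)(CC)CC)CC(OC)OC)C=C1 | intermediate
18 | (R)-4-[(R)-5,5-dimethoxy-3-methyl-3-(triethylsilyloxy)pentyl]-4-methylcyclopent-2-en-1-one | O=C1C=C[C@](C)(CC[C@@](C)(O[Si](CC)(CC)CC)CC(OC)OC)C1 | intermediate
19 | trimethylsilyl dienol ether of 18, {(S)-3-[(R)-5,5-dimethoxy-3-methyl-3-(triethylsilyloxy)pentyl]-3-methylcyclopenta-1,4-dien-1-yl}oxytrimethylsilane | C[Si](C)(C)OC1=C[C@@](C)(CC[C@@](C)(O[Si](CC)(CC)CC)CC(OC)OC)C=C1 | intermediate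
20 | (3aS,6R)-8-methoxy-3a,6-dimethyl-6-(triethylsilyloxy)-4,5,6,7,8,8a-hexahydroazulen-1(3aH)-one, epimer mixture at C8 and C8a (daucane C6 and C5) | COC1C[C@](C)(O[Si](CC)(CC)CC)CC[C@@]2(C)C=CC(=O)C12 | intermediate
21 | (3aS,6R)-3a,6-dimethyl-6-(triethylsilyloxy)-4,5,6,7-tetrahydroazulen-1(3aH)-one | O=C1C=C[C@]2(C)CC[C@@](C)(O[Si](CC)(CC)CC)CC=C12 | intermediate
22 | (1S,3aS,6R)-3a,6-dimethyl-6-(triethylsilyloxy)-1,3a,4,5,6,7-hexahydroazulen-1-ol (daucane 4β-OH) | O[C@H]1C=C[C@]2(C)CC[C@@](C)(O[Si](CC)(CC)CC)CC=C12 | intermediate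
23 | 8,8a-epoxide of 22, oxirane oxygen cis to the C1 hydroxyl and the 3a-methyl group (daucane 5β,6β-epoxide) | O[C@H]1C=C[C@]2(C)CC[C@@](C)(O[Si](CC)(CC)CC)C[C@H]3O[C@@]123 | intermediate
24 | trimethylsilyl ether of 23 | C[Si](C)(C)O[C@H]1C=C[C@]2(C)CC[C@@](C)(O[Si](CC)(CC)CC)C[C@H]3O[C@@]123 | intermediate
25 | (3aS,6R,8R,8aS)-3a,6-dimethyl-6-(triethylsilyloxy)-8-(trimethylsilyloxy)-4,5,6,7,8,8a-hexahydroazulen-1(3aH)-one (trans-fused, daucane H5 α, 6β-OSiMe3) | C[Si](C)(C)O[C@@H]1C[C@](C)(O[Si](CC)(CC)CC)CC[C@@]2(C)C=CC(=O)[C@H]12 | intermediate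
26 | (1S,4S,5S,6R,8R)-8-(triethylsilyloxy)-6-(trimethylsilyloxy)dauc-2-en-4-ol | C[Si](C)(C)O[C@@H]1C[C@](C)(O[Si](CC)(CC)CC)CC[C@@]2(C)C=C[C@@](O)(C(C)C)[C@H]12 | intermediate
27 | (1S,4S,5S,6R,8R)-8-(triethylsilyloxy)dauc-2-ene-4,6-diol (6β-OH) | O[C@@H]1C[C@](C)(O[Si](CC)(CC)CC)CC[C@@]2(C)C=C[C@@](O)(C(C)C)[C@H]12 | intermediate
28 | (1S,4S,5R,8R)-4-hydroxy-8-(triethylsilyloxy)dauc-2-en-6-one | O=C1C[C@](C)(O[Si](CC)(CC)CC)CC[C@@]2(C)C=C[C@@](O)(C(C)C)[C@H]12 | intermediate
29 | (1S,4S,5S,6S,8R)-8-(triethylsilyloxy)dauc-2-ene-4,6-diol (6α-OH) | O[C@H]1C[C@](C)(O[Si](CC)(CC)CC)CC[C@@]2(C)C=C[C@@](O)(C(C)C)[C@H]12 | intermediate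
30 | vanillic acid, 4-hydroxy-3-methoxybenzoic acid | COc1cc(C(=O)O)ccc1O | starting material
31 | tert-butyldimethylsilyl 4-(tert-butyldimethylsilyloxy)-3-methoxybenzoate | COc1cc(C(=O)O[Si](C)(C)C(C)(C)C)ccc1O[Si](C)(C)C(C)(C)C | intermediate
32 | 4-(tert-butyldimethylsilyloxy)-3-methoxybenzoic acid | COc1cc(C(=O)O)ccc1O[Si](C)(C)C(C)(C)C | intermediate
33 | (1S,4S,5S,6S,8R)-4-hydroxy-8-(triethylsilyloxy)dauc-2-en-6-yl 4-(tert-butyldimethylsilyloxy)-3-methoxybenzoate | COc1cc(C(=O)O[C@H]2C[C@](C)(O[Si](CC)(CC)CC)CC[C@@]3(C)C=C[C@@](O)(C(C)C)[C@H]23)ccc1O[Si](C)(C)C(C)(C)C | intermediate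
34 | (1S,4S,5S,6S,8R)-4,8-dihydroxydauc-2-en-6-yl 4-hydroxy-3-methoxybenzoate, CNP0113302.1 | COc1cc(C(=O)O[C@H]2C[C@](C)(O)CC[C@@]3(C)C=C[C@@](O)(C(C)C)[C@H]23)ccc1O | target

**Step count**

Total: 25 steps. Longest linear sequence: 24 steps (steps 1–22, 24 and 25); step 23 prepares acid 32.

**Steps most likely to fail**

Step 14. The ionised intermediate carries a tertiary cationic terminus at C1, so helix inversion or full dissociation of the pivalate may compete with ring closure and erode the C3-to-C1 chirality transfer; 1,3-acyloxy shift to an allenyl ester is a second drain. The fallback sets out from enal 12 and comes back at cyclopentenone 18. It builds C1 by a sigmatropic chirality transfer instead. Addition of Me2Zn to 12 under catalysis by (+)-MIB (3-exo-morpholinoisoborneol, antipode chosen for the R carbinol) would give the (R)-allylic alcohol F1. Johnson–Claisen rearrangement of F1 with trimethyl orthoacetate and catalytic propionic acid passes the carbinol configuration to C1 through a chair transition state and would give the γ,δ-unsaturated methyl ester F2. Treatment with MeNH(OMe)·HCl and i-PrMgCl would give the Weinreb amide F3, and vinylmagnesium bromide the vinyl ketone F4. Ring-closing metathesis of F4 with the second-generation Grubbs catalyst would close 18 with loss of propene.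

Step 15. The seven-membered ring closure may lose out to intermolecular acetal addition or to protodesilylation of the dienol ether, and the Lewis acid may strip the tertiary silyl ether. The fallback sets out from 18 and comes back at dienone 21. Chemoselective acetal cleavage with Et3SiOTf and 2,4,6-collidine followed by water would give the keto aldehyde F5. Base-mediated intramolecular aldol condensation of F5 (NaOMe, MeOH, 0 °C), in which the C5 enolate attacks the aldehyde and the aldol dehydrates, would give 21; the reaction is kept short and cold to limit β-elimination of the silyloxy group and Michael addition of the aldehyde enolate to C2.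

Step 19. After ionisation at C5, migration of the C1–C10 bond or proton loss may compete with the hydride shift, and the allylic silyl ether may ionise at C4. The fallback sets out from dienol 22 and comes back at diol 29. It adds H and O across C5=C6 in one syn event. Excess 9-BBN first converts the hydroxyl into its borinate and then hydroborates C5=C6 from the α face, away from the borinate and the angular methyl group; alkaline H2O2 would give the diol F6 (H5 α, 6α-OH). MnO2 oxidises only the allylic C4 alcohol and would give the hydroxy enone F7. Addition of i-PrMgCl/CeCl3 to F7 from the α face would give 29 directly, without the oxidation and reduction at C6.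

**Further compounds**

F1 | step 14 | (2R,3E,7R)-9,9-dimethoxy-4,7-dimethyl-7-(triethylsilyloxy)non-3-en-2-ol | C[C@@H](O)/C=C(C)/CC[C@@](C)(O[Si](CC)(CC)CC)CC(OC)OC
F2 | step 14 | methyl (3R,6R)-8,8-dimethoxy-3,6-dimethyl-3-[(E)-prop-1-en-1-yl]-6-(triethylsilyloxy)octanoate | COC(=O)C[C@](C)(/C=C/C)CC[C@@](C)(O[Si](CC)(CC)CC)CC(OC)OC
F3 | step 14 | (3R,6R)-N,8,8-trimethoxy-N,3,6-trimethyl-3-[(E)-prop-1-en-1-yl]-6-(triethylsilyloxy)octanamide | CON(C)C(=O)C[C@](C)(/C=C/C)CC[C@@](C)(O[Si](CC)(CC)CC)CC(OC)OC
F4 | step 14 | (5R,8R)-10,10-dimethoxy-5,8-dimethyl-5-[(E)-prop-1-en-1-yl]-8-(triethylsilyloxy)dec-1-en-3-one | C=CC(=O)C[C@](C)(/C=C/C)CC[C@@](C)(O[Si](CC)(CC)CC)CC(OC)OC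
F5 | step 15 | (R)-3-methyl-5-[(R)-1-methyl-4-oxocyclopent-2-en-1-yl]-3-(triethylsilyloxy)pentanal | O=CC[C@](C)(O[Si](CC)(CC)CC)CC[C@@]1(C)C=CC(=O)C1
F6 | step 19 | (1S,3aS,6R,8S,8aS)-3a,6-dimethyl-6-(triethylsilyloxy)-1,3a,4,5,6,7,8,8a-octahydroazulene-1,8-diol | O[C@H]1C[C@](C)(O[Si](CC)(CC)CC)CC[C@@]2(C)C=C[C@H](O)[C@H]12
F7 | step 19 | (3aS,6R,8S,8aS)-8-hydroxy-3a,6-dimethyl-6-(triethylsilyloxy)-4,5,6,7,8,8a-hexahydroazulen-1(3aH)-one | O[C@H]1C[C@](C)(O[Si](CC)(CC)CC)CC[C@@]2(C)C=CC(=O)[C@H]12
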